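Both bicyclic halves of the target are the same trans-fused oxepane–cyclohexane, so the synthesis rests on one building block made once and used twice: rings C and D, which share the C15–C21 bond. Those two carbons are the carbons of a trisubstituted epoxide, and an epoxonium ion centred on O20 forms its two new bonds, O20–C19 and C14–C15, in a single Lewis-acid operation that closes both rings and sets C14 and C15. The precursor is an acyclic (S,S,S)-diepoxide carrying an allylsilane terminator. The resulting C24-methylene bicycle is elaborated divergently to both halves, which are joined at C12–C13 by Julia–Kocienski olefination.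

Key step: step 7

Numbering: skeleton atoms 1–24 follow the target SMILES (acetyl, methyl, hydroxyl and oxo atoms not counted). O5 and O20 are the ring oxygens. Ring A = O5, C6–C10, C4; ring B = C1–C4, C10, C11; ring C = C14, C15, C21–C24; ring D = C15–C19, O20, C21. When bicycle 14 serves the ring A/B half, its atoms C24…C13 become C1…C12 in that order (O20 becomes O5).

Remark on the chemistry: the allylsilane double bond is Z by the CIP rules (CH2SiMe3 outranks the chain) although the carbon chain runs trans across it, and the all-S diepoxide needs the L-fructose-derived enantiomer of the usual Shi ketone, assumed purchasable or made from L-sorbose.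

Step 1
Reactants: 1 ethyl acetoacetate; 2 geranyl bromide
Product: 4 ethyl (6E)-7,11-dimethyl-3-oxododeca-6,10-dienoate, via acetoacetate dianion 3 (not isolated)
Conditions: NaH, THF, 0 °C; n-BuLi, 0 °C; then 2, 0 °C → rt
Reagents that add atoms: none
Why: γ-Alkylation of the acetoacetate dianion, whose terminal carbanion is the more reactive site, displaces the primary allylic bromide by SN2 and leaves the E double bond untouched.

Step 2
Reactants: 4 ethyl (6E)-7,11-dimethyl-3-oxododeca-6,10-dienoate
Product: 6 ethyl (2Z,6E)-7,11-dimethyl-3-{[(trifluoromethyl)sulfonyl]oxy}dodeca-2,6,10-trienoate, via potassium enolate 5 (not isolated)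
Conditions: KN(SiMe3)2, THF, −78 °C; then PhNTf2, −78 °C → rt
Reagents that add atoms: N-phenyl-bis(trifluoromethanesulfonimide), O=S(=O)(N(c1ccccc1)S(=O)(=O)C(F)(F)F)C(F)(F)F
Why: Stereoselective enol triflate formation: the metal-chelated enolate of the β-keto ester is O-sulfonylated with the triflate cis to the ester (Z).

Step 3
Reactants: 6 ethyl (2Z,6E)-7,11-dimethyl-3-{[(trifluoromethyl)sulfonyl]oxy}dodeca-2,6,10-trienoate; 7 (trimethylsilyl)methylmagnesium chloride
Product: 8 ethyl (2Z,6E)-7,11-dimethyl-3-[(trimethylsilyl)methyl]dodeca-2,6,10-trienoate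
Conditions: Ni(acac)2 (cat.), THF, 0 °C → rt
Reagents that add atoms: none
Why: Kumada-type nickel-catalysed cross-coupling of an activated enol triflate with a Grignard reagent lacking β-hydrogens should proceed with retention of alkene geometry, and the ester is not attacked at this temperature.

Step 4
Reactants: 8 ethyl (2Z,6E)-7,11-dimethyl-3-[(trimethylsilyl)methyl]dodeca-2,6,10-trienoate
Product: 9 ethyl (2Z,6S,7S,10S)-6,7:10,11-diepoxy-7,11-dimethyl-3-[(trimethylsilyl)methyl]dodec-2-enoate
Conditions: L-fructose-derived Shi ketone (1,2:4,5-di-O-isopropylidene-β-L-erythro-2,3-hexodiulo-2,6-pyranose), Oxone (KHSO5), K2CO3, Bu4NHSO4, MeCN/CH2(OMe)2, aq. Na2B4O7/Na2EDTA buffer, 0 °C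
Reagents that add atoms: potassium peroxymonosulfate, [K+].[O-]S(=O)(=O)OO
Why: Shi asymmetric epoxidation: the chiral dioxirane attacks only the two electron-rich trisubstituted alkenes (the enoate alkene is deactivated) through a spiro transition state, and the L-series catalyst should set 6S, 7S and 10S under catalyst control.

Step 5
Reactants: 9 ethyl (2Z,6S,7S,10S)-6,7:10,11-diepoxy-7,11-dimethyl-3-[(trimethylsilyl)methyl]dodec-2-enoate
Product: 10 (2Z,6S,7S,10S)-6,7:10,11-diepoxy-7,11-dimethyl-3-[(trimethylsilyl)methyl]dodec-2-en-1-ol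
Conditions: i-Bu2AlH, CH2Cl2, −78 °C; aq. potassium sodium tartrate
Reagents that add atoms: none
Why: 1,2-Reduction of the conjugated ester by the aluminium hydride at −78 °C, where trisubstituted epoxides and the allylsilane are inert.

Step 6
Reactants: 10 (2Z,6S,7S,10S)-6,7:10,11-diepoxy-7,11-dimethyl-3-[(trimethylsilyl)methyl]dodec-2-en-1-ol
Product: 11 tert-butyldimethylsilyl ether of 10 [(2Z,6S,7S,10S)-diepoxy allylsilane, cascade precursor]
Conditions: t-BuMe2SiCl, imidazole, CH2Cl2, 0 °C → rt
Reagents that add atoms: tert-butyldimethylsilyl chloride, CC(C)(C)[Si](C)(C)Cl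
Why: Standard silylation of a primary allylic alcohol under neutral-basic conditions that spare the epoxides and the acid-sensitive allylsilane; the bulky silyl ether oxygen is a poor Lewis base for the next step.

Step 7
Reactants: 11 tert-butyldimethylsilyl ether of 10
Product: 14 (3S,5aS,6R,9aS)-6-({[tert-butyl(dimethyl)silyl]oxy}methyl)-2,2,5a-trimethyl-7-methylidenedecahydro-1-benzoxepin-3-ol (rings C/D with C24 methylene), via epoxonium triflate 12 (not isolated), via trimethylsilyl ether 13 (not isolated)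
Conditions: Me3SiOTf (1.2 equiv), 2,6-di-tert-butyl-4-methylpyridine, CH2Cl2, −78 °C; then K2CO3, MeOH, rt
Reagents that add atoms: none
Why: Me3SiOTf silylates the terminal epoxide oxygen, and the neighbouring epoxide oxygen O20 opens it at the dimethyl-substituted carbon C19 (retention at C18, whose C–O bond is untouched) to give the bicyclic epoxonium ion 12; the allylsilane carbon C14 then attacks tertiary C15 anti to the departing O20, and loss of Me3Si+ leaves the C24 methylene. This is the known Lewis-acid-promoted endo-selective cascade of 1,5-diepoxides through epoxonium ions terminated by allyl-, propargyl- or enol-silanes, an oxa-variant of epoxy-polyene cyclisation. Ring D (oxepane) arises by endo opening of the epoxonium, that is, cleavage of the O20–C15 fusion bond so that the six-membered oxonium ring expands to seven, and ring C closes 6-endo with respect to both the epoxonium and the alkene. C15 is set by inversion in the anti opening of the enantiopure trans epoxide, which also fixes the trans C15–C21 fusion, and C14 by the chair transition state, in which the trans disposition of the carbon chain across the allylsilane double bond places C13 equatorial, cis to the C15 methyl. The step needs opening at the tertiary carbon twice and chair folding; the methyl groups at C19 and C15 stabilise positive charge at exactly those carbons, the β-silicon effect makes C14 the nucleophilic terminus and fixes the alkene position, and the hindered pyridine base suppresses protodesilylation.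

Step 8
Reactants: 14 ring C/D oxepanol (used here as the ring A/B building block)
Product: 15 C7 benzyl ether of 14 (C1 exocyclic methylene, C12 tert-butyldimethylsilyl ether)
Conditions: NaH, BnBr, Bu4NI (cat.), THF/DMF, 0 °C → rt
Reagents that add atoms: benzyl bromide, BrCc1ccccc1
Why: Williamson etherification of the secondary alkoxide; this benzyl group is what later distinguishes C7 (stays an alcohol) from C18 (becomes the ketone).

Step 9
Reactants: 15 C7 benzyl ether of 14
Product: 17 ring A/B ketone (C1 oxo; C7 benzyl ether; C12 tert-butyldimethylsilyl ether), via vicinal diol 16 (not isolated)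
Conditions: OsO4 (cat.), NaIO4, 2,6-lutidine, dioxane/H2O, rt
Reagents that add atoms: osmium tetroxide, O=[Os](=O)(=O)=O (oxygen carrier, regenerated by sodium periodate, [Na+].[O-]I(=O)(=O)=O)
Why: Lemieux–Johnson oxidative cleavage of the 1,1-disubstituted alkene, chosen over ozone to spare the benzyl ether; C11 next to the new ketone already carries its substituent in the preferred equatorial position.

Step 10
Reactants: 17 ring A/B ketone
Product: 18 (1R) tertiary alcohol (C1 methyl equatorial, hydroxyl axial on the face of the C10 methyl; C7 benzyl ether; C12 silyl ether)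
Conditions: MeMgBr, CeCl3, THF, −78 → 0 °C
Reagents that add atoms: methylmagnesium bromide, C[Mg]Br
Why: Grignard 1,2-addition, with CeCl3 to suppress enolisation; the axial C10 methyl blocks the axial trajectory (1,3-diaxial), so methyl should enter equatorially and give the axial C1 hydroxyl (1R).

Step 11
Reactants: 18 (1R) tertiary alcohol
Product: 19 ring A/B diol (C12 primary OH, C1 tertiary OH, C7 benzyl ether)
Conditions: Bu4NF, THF, 0 °C → rt
Reagents that add atoms: none
Why: Fluoride cleavage of the primary silyl ether; the benzyl ether and the tertiary alcohol are unaffected.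

Step 12
Reactants: 19 ring A/B diol
Product: 20 C12 (1-phenyl-1H-tetrazol-5-yl) sulfide (C1 tertiary OH free)
Conditions: 1-phenyl-1H-tetrazole-5-thiol, PPh3, i-PrO2CN=NCO2i-Pr, THF, 0 °C → rt
Reagents that add atoms: 1-phenyl-1H-tetrazole-5-thiol, Sc1nnnn1-c1ccccc1
Why: Mitsunobu thioetherification activates only the primary alcohol, and the acidic, highly nucleophilic thiol should outrun any participation by the tertiary hydroxyl.

Step 13
Reactants: 20 C12 tetrazolyl sulfide
Product: 21 C12 (1-phenyl-1H-tetrazol-5-yl) sulfone (C1 tertiary OH free)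
Conditions: (NH4)6Mo7O24·4H2O (cat.), 30% H2O2, EtOH, 0 °C → rt
Reagents that add atoms: hydrogen peroxide, OO
Why: Molybdate-catalysed peroxide oxidation of the sulfide to the sulfone, compatible with the benzyl ether and the tertiary alcohol.

Step 14
Reactants: 21 C12 tetrazolyl sulfone
Product: 22 ring A/B sulfone fragment (C1 triethylsilyl ether, C7 benzyl ether, C12 tetrazolyl sulfone)
Conditions: Et3SiOTf, 2,6-lutidine, CH2Cl2, 0 °C → rt
Reagents that add atoms: triethylsilyl trifluoromethanesulfonate, CC[Si](CC)(CC)OS(=O)(=O)C(F)(F)F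
Why: Silyl triflate silylation reaches even the hindered axial tertiary alcohol; masking it keeps an alkoxide from attacking the tetrazole or consuming base in the olefination.

Step 15
Reactants: 14 ring C/D oxepanol
Product: 23 C24 spiro-epoxide (epoxide oxygen equatorial, CH2 axial; C18 OH free; C13 silyl ether)
Conditions: mCPBA, NaHCO3, CH2Cl2, 0 °C
Reagents that add atoms: 3-chloroperoxybenzoic acid, OOC(=O)c1cccc(Cl)c1
Why: Prilezhaev epoxidation; the axial C15 methyl shields the axial face of C24, so the peracid should approach equatorially and place the new oxygen equatorial.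

Step 16
Reactants: 23 C24 spiro-epoxide
Product: 24 (24S) diol (C24 tertiary OH equatorial, methyl axial; C18 OH; C13 silyl ether)
Conditions: LiAlH4, THF, 0 → 40 °C
Reagents that add atoms: none
Why: Hydride opens the epoxide by SN2 at its CH2 carbon, which becomes the axial C24 methyl, while the C24–O bond and hence the configuration set in step 15 is retained.

Step 17
Reactants: 24 (24S) diol
Product: 25 ring C/D triol (C13 primary, C18 secondary, C24 tertiary OH)
Conditions: Bu4NF, THF, rt
Reagents that add atoms: none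
Why: Fluoride desilylation of the primary silyl ether; nothing else in the molecule is fluoride-labile.

Step 18
Reactants: 25 ring C/D triol
Product: 26 tris(triethylsilyl) ether of 25
Conditions: Et3SiOTf (excess), 2,6-lutidine, CH2Cl2, −78 °C → rt
Reagents that add atoms: triethylsilyl trifluoromethanesulfonate, CC[Si](CC)(CC)OS(=O)(=O)C(F)(F)F
Why: Exhaustive silylation with the silyl triflate, which also reaches the tertiary C24 hydroxyl, puts one protecting group on all three oxygens so that no selective protection is needed.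

Step 19
Reactants: 26 tris(triethylsilyl) ether
Product: 27 ring C/D aldehyde fragment (C13 aldehyde; C18 and C24 triethylsilyl ethers)
Conditions: (COCl)2, DMSO, CH2Cl2, −78 → −40 °C; Et3N, −78 → 0 °C
Reagents that add atoms: none
Why: Swern conditions are known to cleave and oxidise a primary triethylsilyl ether in one pot while hindered secondary and tertiary triethylsilyl ethers survive; C14 keeps its equatorial substituent.

Step 20
Reactants: 22 ring A/B sulfone fragment; 27 ring C/D aldehyde fragment
Product: 30 coupled C12=C13 alkene (C7 benzyl ether; C1/C18/C24 triethylsilyl ethers), via potassium sulfonyl carbanion 28 (not isolated), via β-alkoxy sulfone 29 (not isolated)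
Conditions: 22, KN(SiMe3)2, THF, −78 °C; then 27, −78 °C → rt
Reagents that add atoms: none
Why: Julia–Kocienski olefination: the sulfonyl carbanion adds to the aldehyde, the alkoxide transfers the tetrazole from sulfur to oxygen (Smiles rearrangement), and loss of SO2 and tetrazolate gives the alkene, whose geometry is irrelevant; the aldehyde is placed on the half whose β-silyloxy group is equatorial and poorly aligned for elimination.

Step 21
Reactants: 30 coupled alkene
Product: 31 triol (C1 and C24 tertiary OH, C18 secondary OH; C7 benzyl ether)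
Conditions: Bu4NF, THF, rt → 45 °C
Reagents that add atoms: none
Why: Fluoride removes all three triethylsilyl groups in one operation; benzyl ether and alkene are inert.

Step 22
Reactants: 31 triol
Product: 32 C18 ketone diol (C1 and C24 tertiary OH; C7 benzyl ether)
Conditions: Dess–Martin periodinane, NaHCO3, CH2Cl2, rt
Reagents that add atoms: none
Why: Dess–Martin oxidation can touch only the single secondary alcohol at C18, since the other two are tertiary and C7 is still benzylated.

Step 23
Reactants: 32 C18 ketone diol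
Product: 33 C1,C24 diacetate (C18 ketone; C7 benzyl ether; C12=C13 alkene)
Conditions: Ac2O, DMAP, Et3N, toluene, 60 °C
Reagents that add atoms: acetic anhydride, CC(=O)OC(C)=O
Why: DMAP-catalysed acylation is the standard non-ionising way to esterify hindered tertiary alcohols and avoids the carbocation-forming conditions that would dehydrate them; the ketone has no epimerisable α-centre.

Step 24
Reactants: 33 C1,C24 diacetate
Product: 34 target CNP0298533.1, (1R,4S,7S,10S,11S,14S,15S,21S,24S) in skeleton numbering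
Conditions: H2 (1 atm), 10% Pd/C, EtOAc, rt
Reagents that add atoms: none
Why: Heterogeneous hydrogenation saturates the disubstituted C12=C13 alkene and, in the same operation, hydrogenolyses the C7 benzyl ether; tertiary acetates and the ketone are inert.

Compound list
1 | ethyl acetoacetate | CCOC(=O)CC(C)=O | starting material
2 | geranyl bromide | CC(C)=CCC/C(C)=C/CBr | starting material
3 | ethyl acetoacetate dianion (sodium lithium salt) | [Na+].[Li+].CCOC(=O)[CH-]C(=O)[CH2-] | intermediate (not isolated)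
4 | ethyl (6E)-7,11-dimethyl-3-oxododeca-6,10-dienoate | CCOC(=O)CC(=O)CC/C=C(C)/CCC=C(C)C | intermediate
5 | potassium (Z)-enolate of 4 | CCOC(=O)/C=C(\[O-])CC/C=C(C)/CCC=C(C)C.[K+] | intermediate (not isolated)
6 | ethyl (2Z,6E)-7,11-dimethyl-3-{[(trifluoromethyl)sulfonyl]oxy}dodeca-2,6,10-trienoate | CCOC(=O)/C=C(\OS(=O)(=O)C(F)(F)F)CC/C=C(C)/CCC=C(C)C | intermediate
7 | (trimethylsilyl)methylmagnesium chloride | C[Si](C)(C)C[Mg]Cl | starting material
8 | ethyl (2Z,6E)-7,11-dimethyl-3-[(trimethylsilyl)methyl]dodeca-2,6,10-trienoate | CCOC(=O)/C=C(\C[Si](C)(C)C)CC/C=C(C)/CCC=C(C)C | intermediate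
9 | ethyl (2Z,6S,7S,10S)-6,7:10,11-diepoxy-7,11-dimethyl-3-[(trimethylsilyl)methyl]dodec-2-enoate | CC1(C)O[C@H]1CC[C@]2(C)O[C@H]2CC/C(C[Si](C)(C)C)=C/C(=O)OCC | intermediate
10 | (2Z,6S,7S,10S)-6,7:10,11-diepoxy-7,11-dimethyl-3-[(trimethylsilyl)methyl]dodec-2-en-1-ol | CC1(C)O[C@H]1CC[C@]2(C)O[C@H]2CC/C(C[Si](C)(C)C)=C/CO | intermediate
11 | tert-butyldimethylsilyl ether of 10 (cascade precursor) | CC1(C)O[C@H]1CC[C@]2(C)O[C@H]2CC/C(C[Si](C)(C)C)=C/CO[Si](C)(C)C(C)(C)C | intermediate
12 | bicyclic epoxonium triflate (O20 bonded to C15, C19 and C21; C18 OSiMe3) | C[Si](C)(C)O[C@H]1CC[C@]2(C)[O+](C1(C)C)[C@H]2CC/C(C[Si](C)(C)C)=C/CO[Si](C)(C)C(C)(C)C.[O-]S(=O)(=O)C(F)(F)F | intermediate (not isolated)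
13 | C18 trimethylsilyl ether of 14 | CC(C)(C)[Si](C)(C)OC[C@H]1[C@]2(C)CC[C@H](O[Si](C)(C)C)C(C)(C)O[C@H]2CCC1=C | intermediate (not isolated)
14 | (3S,5aS,6R,9aS)-6-({[tert-butyl(dimethyl)silyl]oxy}methyl)-2,2,5a-trimethyl-7-methylidenedecahydro-1-benzoxepin-3-ol | CC(C)(C)[Si](C)(C)OC[C@H]1[C@]2(C)CC[C@H](O)C(C)(C)O[C@H]2CCC1=C | intermediate
15 | C7 benzyl ether of 14 (ring A/B numbering) | C=C1CC[C@@H]2OC(C)(C)[C@@H](OCc3ccccc3)CC[C@@]2(C)[C@@H]1CO[Si](C)(C)C(C)(C)C | intermediate
16 | vicinal diol from 15 (C1 configuration immaterial) | OCC1(O)CC[C@@H]2OC(C)(C)[C@@H](OCc3ccccc3)CC[C@@]2(C)[C@@H]1CO[Si](C)(C)C(C)(C)C | intermediate (not isolated)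
17 | ring A/B ketone (C1 oxo, C7 OBn, C12 OSi) | O=C1CC[C@@H]2OC(C)(C)[C@@H](OCc3ccccc3)CC[C@@]2(C)[C@@H]1CO[Si](C)(C)C(C)(C)C | intermediate
18 | (1R) tertiary alcohol (C1 OH axial, C7 OBn, C12 OSi) | O[C@]1(C)CC[C@@H]2OC(C)(C)[C@@H](OCc3ccccc3)CC[C@@]2(C)[C@@H]1CO[Si](C)(C)C(C)(C)C | intermediate
19 | ring A/B diol (C1 OH, C12 OH, C7 OBn) | O[C@]1(C)CC[C@@H]2OC(C)(C)[C@@H](OCc3ccccc3)CC[C@@]2(C)[C@@H]1CO | intermediate
20 | C12 (1-phenyl-1H-tetrazol-5-yl) sulfide | O[C@]1(C)CC[C@@H]2OC(C)(C)[C@@H](OCc3ccccc3)CC[C@@]2(C)[C@@H]1CSc1nnnn1-c1ccccc1 | intermediate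
21 | C12 (1-phenyl-1H-tetrazol-5-yl) sulfone, C1 OH free | O[C@]1(C)CC[C@@H]2OC(C)(C)[C@@H](OCc3ccccc3)CC[C@@]2(C)[C@@H]1CS(=O)(=O)c1nnnn1-c1ccccc1 | intermediate
22 | ring A/B sulfone fragment (C1 OSiEt3) | CC[Si](CC)(CC)O[C@]1(C)CC[C@@H]2OC(C)(C)[C@@H](OCc3ccccc3)CC[C@@]2(C)[C@@H]1CS(=O)(=O)c1nnnn1-c1ccccc1 | intermediate
23 | C24 spiro-epoxide (oxygen equatorial) | CC(C)(C)[Si](C)(C)OC[C@H]1[C@]2(C)CC[C@H](O)C(C)(C)O[C@H]2CC[C@@]13CO3 | intermediate
24 | (24S) diol, C13 silyl ether | CC(C)(C)[Si](C)(C)OC[C@H]1[C@]2(C)CC[C@H](O)C(C)(C)O[C@H]2CC[C@]1(C)O | intermediate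
25 | ring C/D triol | OC[C@H]1[C@]2(C)CC[C@H](O)C(C)(C)O[C@H]2CC[C@]1(C)O | intermediate
26 | tris(triethylsilyl) ether of 25 | CC[Si](CC)(CC)OC[C@H]1[C@]2(C)CC[C@H](O[Si](CC)(CC)CC)C(C)(C)O[C@H]2CC[C@]1(C)O[Si](CC)(CC)CC | intermediate
27 | ring C/D aldehyde fragment (C13 CHO; C18, C24 OSiEt3) | O=C[C@H]1[C@]2(C)CC[C@H](O[Si](CC)(CC)CC)C(C)(C)O[C@H]2CC[C@]1(C)O[Si](CC)(CC)CC | intermediate
28 | potassium sulfonyl carbanion of 22 | CC[Si](CC)(CC)O[C@]1(C)CC[C@@H]2OC(C)(C)[C@@H](OCc3ccccc3)CC[C@@]2(C)[C@@H]1[CH-]S(=O)(=O)c1nnnn1-c1ccccc1.[K+] | intermediate (not isolated)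
29 | potassium β-alkoxy sulfone adduct (C12 and C13 configuration immaterial) | CC[Si](CC)(CC)O[C@]1(C)CC[C@@H]2OC(C)(C)[C@@H](OCc3ccccc3)CC[C@@]2(C)[C@@H]1C(C([O-])[C@H]1[C@]2(C)CC[C@H](O[Si](CC)(CC)CC)C(C)(C)O[C@H]2CC[C@]1(C)O[Si](CC)(CC)CC)S(=O)(=O)c1nnnn1-c1ccccc1.[K+] | intermediate (not isolated)
30 | coupled C12=C13 alkene (E shown; C7 OBn; C1, C18, C24 OSiEt3) | CC[Si](CC)(CC)O[C@]1(C)CC[C@@H]2OC(C)(C)[C@@H](OCc3ccccc3)CC[C@@]2(C)[C@@H]1/C=C/[C@H]1[C@]2(C)CC[C@H](O[Si](CC)(CC)CC)C(C)(C)O[C@H]2CC[C@]1(C)O[Si](CC)(CC)CC | intermediate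
31 | triol (C1, C18, C24 OH; C7 OBn) | O[C@]1(C)CC[C@@H]2OC(C)(C)[C@@H](OCc3ccccc3)CC[C@@]2(C)[C@@H]1/C=C/[C@H]1[C@]2(C)CC[C@H](O)C(C)(C)O[C@H]2CC[C@]1(C)O | intermediate
32 | C18 ketone diol (C1, C24 OH; C7 OBn) | O[C@]1(C)CC[C@@H]2OC(C)(C)[C@@H](OCc3ccccc3)CC[C@@]2(C)[C@@H]1/C=C/[C@H]1[C@]2(C)CCC(=O)C(C)(C)O[C@H]2CC[C@]1(C)O | intermediate
33 | C1,C24 diacetate (C18 ketone; C7 OBn; C12=C13) | CC(=O)O[C@]1(C)CC[C@@H]2OC(C)(C)[C@@H](OCc3ccccc3)CC[C@@]2(C)[C@@H]1/C=C/[C@H]1[C@]2(C)CCC(=O)C(C)(C)O[C@H]2CC[C@]1(C)OC(C)=O | intermediate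
34 | CNP0298533.1 | CC(=O)O[C@]1(C)CC[C@@H]2OC(C)(C)[C@@H](O)CC[C@@]2(C)[C@@H]1CC[C@H]1[C@]2(C)CCC(=O)C(C)(C)O[C@H]2CC[C@]1(C)OC(C)=O | target

Total step count: 24. Longest linear sequence: 19 steps (steps 1–14, then 20–24); the ring C/D arm (steps 15–19) is the shorter branch.

Steps most likely to fail

1. Step 7 (epoxonium cascade). The cascade may stop after the first ring through capture of the epoxonium by triflate or loss of a proton. The activated terminal epoxide may instead rearrange by hydride shift, or the allylsilane may be protodesilylated or its allylic silyl ether ionised before the C–C bond forms. The fallback closes the two rings in separate, individually precedented operations, carbocycle first and oxepane second; it sets out from ethyl acetoacetate 1, with geraniol as an extra commercial material, and returns at 14. Sharpless asymmetric epoxidation of geraniol (Ti(O-iPr)4, L-(+)-diethyl tartrate, t-BuOOH, 4 Å sieves, −20 °C) should give (2S,3S)-2,3-epoxygeraniol F1, and I2, PPh3 and imidazole convert it into the epoxy iodide F2. Alkylation of dianion 3 with F2 at low temperature should give the epoxy β-keto ester F3. The conditions of steps 2, 3, 5 and 6 then lead through the enol triflate F4, the allylsilane ester F5 and the allylic alcohol F6 to the silyl ether F7, which carries only the internal epoxide. BF3·OEt2 in CH2Cl2 at −78 °C should effect the classical epoxide–allylsilane cyclisation to the methylenecyclohexanol F8; C14 attacks C15 anti to the epoxide oxygen through a chair, giving the same C14, C15 and C21 configuration as in 14. Shi epoxidation with the L-series ketone should then oxidise the remaining trisubstituted alkene, which reacts faster than the 1,1-disubstituted one, to the hydroxy epoxide F9. Camphorsulfonic acid in CH2Cl2 should finally let the C21 hydroxyl open the epoxide at the dimethyl-substituted C19 (7-endo, retention at C18) to give 14.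

2. Step 20 (Julia–Kocienski union). Addition of a crowded sulfonyl carbanion to a crowded α-branched aldehyde may be slow, so that enolisation of the aldehyde or self-condensation of the sulfone takes over. The fallback avoids carbonyl addition by forming two C–S bonds and extruding SO2 (Ramberg–Bäcklund); it sets out from 19 and 25 and returns at 30. Mitsunobu reaction of diol 19 with thioacetic acid should give the thioacetate F10, and Et3SiOTf with 2,6-lutidine its tertiary triethylsilyl ether F11. Triol 25 with I2, PPh3 and imidazole should give the primary iodide F12, and Et3SiOTf with 2,6-lutidine its bis(triethylsilyl) ether F13. K2CO3 in MeOH/DMF releases the thiolate from F11, which should displace the iodide of F13 to give the sulfide F14. mCPBA with NaHCO3 oxidises this to the sulfone F15. CBr2F2 with KOH on Al2O3 in t-BuOH/CH2Cl2 should then give alkene 30, whose double-bond geometry is immaterial.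

3. Step 23 (double acetylation). Acylation of the axial C1 hydroxyl, which is 1,3-diaxial to the C10 methyl, may be incomplete, and forcing conditions may dehydrate the tertiary alcohols. The fallback acylates the lithium alkoxides before the ketone exists; it sets out from 31 and returns at 33. Et3SiCl and imidazole in DMF should silylate only the secondary C18 hydroxyl to give the mono(triethylsilyl) ether F16. n-BuLi in THF at −78 °C followed by Ac2O should give the diacetate F17. HF·pyridine in THF removes the silyl group to give the C18 alcohol F18, and Dess–Martin oxidation gives 33.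

Further compounds
F1 | step 7 | (2S,3S)-2,3-epoxygeraniol | CC(C)=CCC[C@]1(C)O[C@H]1CO
F2 | step 7 | iodide of (2S,3S)-2,3-epoxygeraniol | CC(C)=CCC[C@]1(C)O[C@H]1CI
F3 | step 7 | ethyl 5-[(2S,3S)-3-methyl-3-(4-methylpent-3-en-1-yl)oxiran-2-yl]-3-oxopentanoate | CC(C)=CCC[C@]1(C)O[C@H]1CCC(=O)CC(=O)OCC
F4 | step 7 | (Z)-enol triflate of F3 | CC(C)=CCC[C@]1(C)O[C@H]1CC/C(OS(=O)(=O)C(F)(F)F)=C/C(=O)OCC
F5 | step 7 | monoepoxy allylsilane ester | CC(C)=CCC[C@]1(C)O[C@H]1CC/C(C[Si](C)(C)C)=C/C(=O)OCC
F6 | step 7 | monoepoxy allylsilane allylic alcohol | CC(C)=CCC[C@]1(C)O[C@H]1CC/C(C[Si](C)(C)C)=C/CO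
F7 | step 7 | tert-butyldimethylsilyl ether of F6 | CC(C)=CCC[C@]1(C)O[C@H]1CC/C(C[Si](C)(C)C)=C/CO[Si](C)(C)C(C)(C)C
F8 | step 7 | methylenecyclohexanol with prenyl-type side chain (ring C closed) | CC(C)(C)[Si](C)(C)OC[C@H]1[C@](C)(CCC=C(C)C)[C@@H](O)CCC1=C
F9 | step 7 | hydroxy (18S)-epoxide of F8 | CC(C)(C)[Si](C)(C)OC[C@H]1[C@](C)(CC[C@@H]2OC2(C)C)[C@@H](O)CCC1=C
F10 | step 20 | ring A/B C12 thioacetate, C1 OH free | O[C@]1(C)CC[C@@H]2OC(C)(C)[C@@H](OCc3ccccc3)CC[C@@]2(C)[C@@H]1CSC(C)=O
F11 | step 20 | ring A/B C12 thioacetate, C1 triethylsilyl ether | CC[Si](CC)(CC)O[C@]1(C)CC[C@@H]2OC(C)(C)[C@@H](OCc3ccccc3)CC[C@@]2(C)[C@@H]1CSC(C)=O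
F12 | step 20 | ring C/D C13 iodide diol | IC[C@H]1[C@]2(C)CC[C@H](O)C(C)(C)O[C@H]2CC[C@]1(C)O
F13 | step 20 | ring C/D C13 iodide bis(triethylsilyl) ether | IC[C@H]1[C@]2(C)CC[C@H](O[Si](CC)(CC)CC)C(C)(C)O[C@H]2CC[C@]1(C)O[Si](CC)(CC)CC
F14 | step 20 | C12–S–C13 sulfide | CC[Si](CC)(CC)O[C@]1(C)CC[C@@H]2OC(C)(C)[C@@H](OCc3ccccc3)CC[C@@]2(C)[C@@H]1CSC[C@H]1[C@]2(C)CC[C@H](O[Si](CC)(CC)CC)C(C)(C)O[C@H]2CC[C@]1(C)O[Si](CC)(CC)CC
F15 | step 20 | C12–SO2–C13 sulfone | CC[Si](CC)(CC)O[C@]1(C)CC[C@@H]2OC(C)(C)[C@@H](OCc3ccccc3)CC[C@@]2(C)[C@@H]1CS(=O)(=O)C[C@H]1[C@]2(C)CC[C@H](O[Si](CC)(CC)CC)C(C)(C)O[C@H]2CC[C@]1(C)O[Si](CC)(CC)CC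
F16 | step 23 | C18 mono(triethylsilyl) ether of 31 | O[C@]1(C)CC[C@@H]2OC(C)(C)[C@@H](OCc3ccccc3)CC[C@@]2(C)[C@@H]1/C=C/[C@H]1[C@]2(C)CC[C@H](O[Si](CC)(CC)CC)C(C)(C)O[C@H]2CC[C@]1(C)O
F17 | step 23 | C1,C24 diacetate, C18 triethylsilyl ether | CC(=O)O[C@]1(C)CC[C@@H]2OC(C)(C)[C@@H](OCc3ccccc3)CC[C@@]2(C)[C@@H]1/C=C/[C@H]1[C@]2(C)CC[C@H](O[Si](CC)(CC)CC)C(C)(C)O[C@H]2CC[C@]1(C)OC(C)=O
F18 | step 23 | C1,C24 diacetate, C18 alcohol | CC(=O)O[C@]1(C)CC[C@@H]2OC(C)(C)[C@@H](OCc3ccccc3)CC[C@@]2(C)[C@@H]1/C=C/[C@H]1[C@]2(C)CC[C@H](O)C(C)(C)O[C@H]2CC[C@]1(C)OC(C)=O
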